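I wanted to know how much left-handed product the flask held at its reading time, and which change would raise it most.

- how much left-handed product there is at 6.0 min, in percent of the left-handed substrate and right-handed substrate together charged
- the change that raises the amount of left-handed product at 6.0 min, in percent of the left-handed substrate and right-handed substrate together charged most ("none" if none brings more than 2 percentage points) (south / west / north / none)
- amount of left-handed product at 6.0 min, in percent of the left-handed substrate and right-handed substrate together charged, after north

common to all: gas 0.79 mM (held)
- dawn: left-handed substrate 10 mM; right-handed substrate 10 mM; catalyst 0.17 mM; run made earlier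
- autumn: left-handed substrate 10 mM; right-handed substrate 10 mM; catalyst 0.38 mM; run made earlier
- midnight: left-handed substrate 20 mM; right-handed substrate 20 mM; catalyst 0.25 mM; run made earlier
- flask: left-handed substrate 10 mM; right-handed substrate 10 mM; catalyst 0.25 mM; time 6.0 min

- dawn (time / min: left-handed product / %): 0.500: 0; 0.833: 0; 1.33: 3; 2.00: 4; 3.00: 8; 5.00: 6; 8.00: 13
- autumn (time / min: left-handed product / %): 0.417: 0; 1.00: 0; 2.00: 5; 3.00: 11; 4.00: 12; 6.00: 16; 8.00: 19
- midnight (time / min: left-handed product / %): 0.500: 1; 1.00: 2; 2.00: 0; 4.00: 5; 8.00: 12

(readings scatter by 1.5 percentage points)

I worked with the fraction of left-handed substrate left, which is one minus twice the percentage read, since that substrate was half the charge. From the last reading of each run I took the resistance, meaning the time divided by the natural logarithm of one over the fraction left, the inverse of a pseudo-first-order constant: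

- dawn, catalyst 0.17 mM: 74.0% left, resistance 26.6 min
- autumn, catalyst 0.38 mM: 62.0% left, resistance 16.7 min
- midnight, catalyst 0.25 mM, double substrate: 76.0% left, resistance 29.2 min

From dawn to autumn the catalyst rose 2.24-fold, but the resistance fell 1.59-fold. So I read it as two resistances in series, as on a double-reciprocal line: one for reaction, going as one over catalyst, and one for gas transfer, going with substrate. These two rows gave a reaction coefficient of 3.03 min·mM and a transfer term of 8.77 min. The midnight row then tested the split: doubling the transfer term predicted 29.6 min, and the reading gave 29.2 min.

For the flask the sum was 20.9 min, so I expected 12.5%. Doubling saturation halves both terms, giving 21.9% for south. West gave 16.6%, and north gave 15.3%.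

The forecast, holding that “gas transfer is partly limiting”, gave 13%, south as best, and 16.5% after north.

The flask gave 12.6%, with south best at 10 percentage points of gain, against 4.4 points for west and 3.7 points for north, and 16.2% after north.

    reagent + catalyst + left-handed substrate → catalyst + left-handed product (k = 8170 M⁻² s⁻¹)
    reagent + catalyst + right-handed substrate → catalyst + right-handed product (k = 1590 M⁻² s⁻¹)
    left-handed substrate ⇌ right-handed substrate (k = 2.44 × 10⁻⁴ s⁻¹)
    gas ⇌ reagent, rate k4*(csat - [reagent]) (kL = 0.0245 s⁻¹)

The left-handed product in the flask stayed low mainly for being read so early: the flask held 12.6% at 6.0 min, and the same flask left until 60.0 min held 59.7%, a difference of 47 points. Read at 1.5 min, the resistance gave 3.47%, and the flask computed 2.76%.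

(The data are simulated with constants of no real substance, noise included.)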